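The trap in a dosed flask is to read a rising target as the pace of the catalyst. When catalyst sets the pace, the bench rule gives early product in proportion to it, so elm, with 1.55 times the catalyst of ash, should have held that much more target at 3.00 min. The readings gave a ratio of 1.06, and at 1.00 min the two runs stood level at 9.9%. So the rule failed inside these runs: during the feed, target kept step with the substrate going in.

| flask | substrate | catalyst | remark | time |
|---|---|---|---|---|
| ash | 1 mM (fed, over 4.0 min) | 1.1 µM | the very flask that is asked about, followed so far; the fed solution adds 0.10 times the starting volume |  |
| elm | 1 mM (fed, over 4.0 min) | 1.7 µM | run made earlier; the fed solution adds 0.10 times the starting volume |  |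
| flask | 1.0 mM (fed, over 4.0 min) | 1.1 µM | the fed solution adds 0.10 times the starting volume | 50 min |

| run | time / min | target / % |
|---|---|---|
| ash | 1.00 | 9.9 |
| ash | 3.00 | 29.6 |
| ash | 8.00 | 28.9 |
| ash | 20.0 | 11.1 |
| elm | 1.00 | 9.9 |
| elm | 3.00 | 31.3 |
| elm | 8.00 | 28.5 |
| elm | 20.0 | 10.4 |

(scatter of a reading: 0.5 percentage points)

- charges are per starting volume, the dose included; the dosed solution carries all of it
- percentages count the whole charge, also what has not yet gone in

1. when, up to 50 min, the flask holds most target
2. the amount of target, in percent of the substrate charged, at that time
3. the first time at which target reaches 28%, in the same percent, in min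

I therefore reckoned from the feed instead. In ash, the flask asked about, the reading of target was 29.6% at 3.00 min, with 75.0% of the charge fed, which reads as 39.5%. I call this s, the feed share: target present during the feed as a fraction of the substrate fed so far. The reading at 1.00 min gives 39.6%. Ash had fallen to 28.9% by 8.00 min, so I put the peak near the end of the feed, at 4.0 min, with s of the charge as target. The same share puts the level of 28% at 2.84 min.

The forecast gave 39.3% at 4 min, and the level at 2.85 min: “So the peak sits at the end of the feed, near 39 to 40 %.” My own figures were 39.5% and 2.84 min.

The flask held most target at 4.29 min, with 39.7% against the feed share of 39.5%, and reached the level at 2.82 min against my 2.84 min.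

    substrate + catalyst ⇌ catalyst + target (K = 0.980, k = 34000 /M/s)
    substrate → side product (k = 0.00300 /s)

At 9.46 min the path to side product used substrate at 0.088 of the forward rate of the catalysed step. At 50.0 min that step relaxed with a half-life of 0.168 min, short against that time, which makes it what is called a pre-equilibrium. A neighbouring flask, the same but with 2.8 × 10⁻⁴ mM of catalyst, a quarter of the flask's, peaked at 35.1%, which is 4.4 percentage points below the feed share.

The numbers in the tables were generated by integration from invented constants, and the scatter is random.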